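The early minutes of these four runs are where I begin, and the three flasks below differ in how their charges meet.

| run | time / min | complex with one exchanged / % | starting complex / % |
|---|---|---|---|
| Tuesday's | 0.667 | 17.7 | 82.3 |
| Tuesday's | 1.00 | 22.5 | 76.2 |
| Tuesday's | 1.33 | 29.2 | 69.8 |
| Tuesday's | 2.50 | 41.5 | 54.4 |
| Tuesday's | 3.00 | 48.2 | 50.0 |
| Tuesday's | 5.00 | 59.6 | 36.1 |
| Tuesday's | 8.00 | 66.4 | 26.2 |
| Sunday's | 0.333 | 5.2 | 96.1 |
| Sunday's | 1.00 | 12.4 | 85.6 |
| Sunday's | 2.00 | 22.0 | 76.6 |
| Sunday's | 3.00 | 28.2 | 71.0 |
| Sunday's | 4.00 | 30.5 | 64.8 |
| Sunday's | 5.00 | 33.8 | 63.1 |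
| Sunday's | 6.00 | 40.1 | 59.2 |
| Monday's | 1.00 | 18.4 | 80.2 |
| Monday's | 2.00 | 29.1 | 68.5 |
| Monday's | 3.00 | 37.4 | 62.3 |
| Monday's | 4.00 | 45.2 | 54.5 |
| Monday's | 5.00 | 50.1 | 48.9 |
| Monday's | 6.00 | 51.3 | 42.9 |
| Wednesday's | 0.500 | 12.9 | 85.8 |
| Wednesday's | 1.00 | 23.0 | 75.4 |
| Wednesday's | 2.00 | 35.9 | 64.0 |
| Wednesday's | 3.00 | 42.8 | 53.0 |
| Wednesday's | 6.00 | 59.0 | 39.5 |

(readings scatter by 1 percentage point)

| flask | starting complex | incoming ligand | remark | time |
|---|---|---|---|---|
| Tuesday's | 29 mM | 52.2 mM | run made earlier |  |
| Sunday's | 29 mM | 26 mM | run made earlier |  |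
| Monday's | 29 mM | 39 mM | run made earlier |  |
| Wednesday's | 44 mM | 52.2 mM | run made earlier |  |
| spring | 29 mM | 52.2 mM | everything together at the start | 8.0 min |
| summer | 29 mM (fed, over 3.0 min) | 52.2 mM | all else is in the flask from the start; the feed brings no volume worth counting | 8.0 min |
| midnight | 29 mM | 52.2 mM (fed, over 3.0 min) | all else is in the flask from the start; the feed brings no volume worth counting | 8.0 min |

- a reading or a percentage of complex with one exchanged counts all its forms, free or not

- the flask with the highest amount of complex with one exchanged, in percent of the starting complex charged ("all alike" if they lie within 1.5 percentage points) (spring / summer / midnight / all alike)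
- final complex with one exchanged, as a percentage of the starting complex charged, in spring
- final complex with one exchanged, as a percentage of the starting complex charged, in summer
- final complex with one exchanged, as a percentage of the starting complex charged, in midnight

What does the start give? Monday's first reading leaves 80.2 % of the starting complex after 1.00 min, and the logarithm of that loss over time and ligand charge reads as a second-order constant k = 5.66 M⁻¹ min⁻¹.

Does k hold late? Tuesday's starting complex falls from 36.1 % to 26.2 % between 5.00 min and 8.00 min, a slope that with k asks for 18.9 mM of incoming ligand, but the balance of the first exchange leaves 32.2 mM, which is more, so ligand is going elsewhere.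

At what rate, if it decays by itself? The missing ligand, spread over 6.50 min at a mean of 35.5 mM, reads as a decay constant kd = 0.0578 min⁻¹.

What do I carry? With the whole charge of starting complex, 2.84 is S, the rate at which incoming ligand enters the first exchange over the rate at which it decays, k[starting complex]/kd, a selectivity factor.

And the two feeds? In summer S climbs from nothing and stays below 2.84 during the feed, and I reckon that decay from up to 52.2 mM of ligand takes at most 9.05 mM over 3.0 min, whereas midnight's rising ligand averages at most half its charge, so I reckon at most 4.52 mM, less. With that difference of 4.52 mM and Tuesday's last 26.2 % of starting complex as stand-in over the remaining 5.00 min, I estimate summer's cost at 3.4 percentage points; spring has Tuesday's charges, so I read its answer as Tuesday's 66.4 % and commit to the order spring, midnight, summer.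

The forecast gives spring first, with 66.2 %, 62.6 % and 62.9 % for spring, summer and midnight, on the ground that “each feed lags by about 1.7 min”, and my reckoning parts from it on the gap between the feeds.

Spring, the highest, gives 68.0 %, midnight 64.3 % and summer 60.9 %, a gap of 3.4 points between the feeds; S, which I read as 2.84, stands at 3.0 at spring's start, and my 2.84 taken on spring's 26.0 % of starting complex at 8.00 min gives 0.738. By 3.00 min the first exchange had brought complex with one exchanged to 27.8 % in summer and 30.2 % in midnight, while decomposed reagent reached 7.68 mM in summer, more than midnight's 3.66 mM. The first exchange then ran on as crystals grew, to 51.9 % in summer and 55.3 % in midnight at 8.00 min.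

    starting complex + incoming ligand → leaving ligand + complex with one exchanged (k = 5.80 M⁻¹ min⁻¹)
    complex with one exchanged + incoming ligand → leaving ligand + complex with two exchanged (k = 0.770 M⁻¹ min⁻¹)
    leaving ligand + complex with one exchanged → side product (k = 2.70 M⁻¹ min⁻¹)
    crystals ⇌ complex with one exchanged, rate k4*(cs4 - [complex with one exchanged]) while solid is left; crystals form when [complex with one exchanged] > cs4 (solubility = 1.70 mM, k = 1.20 min⁻¹)
    incoming ligand → decomposed reagent (k = 0.0570 min⁻¹)

In the neighbour of spring charged with 13 mM of incoming ligand, S starts at the same 2.84, so S/(1+S), or 74.0 %, of the ligand used enters the first exchange, and holding the starting complex at its charge gives 27.5 % of complex with one exchanged. The computed flask gives 24.4 %, with 74.5 % of starting complex left.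

The runs are simulated for an exercise, noise included.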